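A direct plan would build a C2-symmetric trans-3,5-dimethyl-1,2-dioxolane and then break its symmetry.
It would epoxidise a skipped dienediol twice (Sharpless) to diepoxide A1 and let H2O2 open both tertiary epoxide carbons in one pot to dioxolane tetraol A2.
It would then cut back and regrow the arms (glycol cleavage, methylenation, hydroboration) to diol A3, brominate one arm to A4, couple trienylborane A5 by a B-alkyl Suzuki reaction and oxidise the other arm to the acid.
Its weakest points would be:
(a) the double perhydrolysis: both quaternary stereocentres and the ring closure would rest on clean inversion at two tertiary carbons and on peroxide, not hydroxyl, closing the ring; any cation character would scramble them;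
(b) the cleavage, methylenation, hydroboration and monobromination stretch: five steps that remove and replace two carbons and end in a statistical desymmetrisation;
(c) the alkyl–alkyl Suzuki coupling: zerovalent palladium, PCy3 and a borane would meet the O–O bond on the most advanced intermediate.

Plan of the new route
- The retrosynthesis cuts C7'=C8' (Julia–Kocienski), then C2'–C3' (cross-metathesis, alkene then saturated), then C5–C1' (allylation), and only then the ring bonds O1–C5 and O2–C3.
- Feature used: C3 and C5 stand 1,3 across C4, so the carboxyl oxygen of the C3 acetic acid arm can reach C5 and close a six-membered lactone over the dioxolane (a 2,6,7-trioxabicyclo[3.2.1]octan-3-one). This bridge can exist only with the arm and C5–O cis, and in it C5 is a peroxyketal carbon that ionises to a cation stabilised by O1.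
- Ring order: 4,6-dimethyl-2H-pyran-2-one, whose seven carbons are C5 with its methyl, C4, C3 with its methyl and the two arm carbons, is opened; amine-catalysed addition of H2O2 sets C3 and closes the dioxolane as a hemiketal; acid then closes the lactone bridge.
- Allylation with inversion at C5 opens the bridge, frees the acid and leaves the C5 methyl cis to the arm, which is the trans-dimethyl ring; the configuration of C5 before this step is irrelevant.
- No peroxide displaces at a tertiary carbon, no carbon is removed and put back, the two arms differ from the first step, and the chain is joined by metathesis and olefination, not by palladium, phosphine and borane.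

Key step: step 4

Remark: locants C1'–C15' count the side chain outwards from ring carbon C5; the target is the (3R,5S) isomer, in which the two ring methyl groups are trans.
Remark: the sense of induction in step 2 is not assigned in advance; both pseudo-enantiomeric amines would be tried with no other change.

Step 1
Reactants: 1 4,6-dimethyl-2H-pyran-2-one
Product: 3 methyl (2Z)-3-methyl-5-oxohex-2-enoate, via sodium dienolate 2 (not isolated)
Conditions: NaOMe (1.1 equiv), MeOH, 0 °C; AcOH (1.1 equiv), −40 °C; used crude
Reagents that add atoms: sodium methoxide, C[O-].[Na+]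
Why: Acyl substitution at the lactone carbonyl opens the ring because the leaving group is the delocalised dienolate 2, and kinetic protonation next to the ketone returns the keto ester with the ring (Z) geometry; alkene position and geometry of 3 do not matter for step 2.

Step 2
Reactants: 3 methyl (2Z)-3-methyl-5-oxohex-2-enoate
Product: 5 methyl 2-[(3R)-5-hydroxy-3,5-dimethyl-1,2-dioxolan-3-yl]acetate (both C5 epimers), via hydroperoxy ketone 4 (not isolated)
Conditions: 9-amino-9-deoxy-epi-quinine or 9-amino-9-deoxy-epi-quinidine (10 mol %, the one with which the 3R hydroperoxide prevails), Cl3CCO2H (20 mol %), 50% aq. H2O2 (3 equiv), 1,4-dioxane, 30 °C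
Reagents that add atoms: hydrogen peroxide, OO
Why: Proposed new method: the primary amine condenses with the C5 ketone, the dienamine is protonated at C2 to the conjugated iminium ion CH3C(=N+HR)CH=C(CH3)CH2CO2Me, H2O2 held by the protonated quinuclidine adds to one face of C3 (catalyst control of the new stereocentre), and hydrolysis gives 4, whose OOH adds reversibly to the C5 ketone (5-exo-trig) to close the dioxolane; all alkene isomers of 3 should funnel through the common dienamine, and an N–H···O=C hydrogen bond to the ester arm should single out one iminium geometry; the closest known reactions are the cinchona-amine-salt-catalysed hydroperoxidation of acyclic β-monosubstituted enones to peroxyhemiketals and the epoxidation of 3-substituted cyclic enones, in which H2O2 adds to a β,β-disubstituted iminium ion.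

Step 3
Reactants: 5 methyl 2-[(3R)-5-hydroxy-3,5-dimethyl-1,2-dioxolan-3-yl]acetate
Product: 6 (1S,5R)-1,5-dimethyl-2,6,7-trioxabicyclo[3.2.1]octan-3-one
Conditions: TsOH·H2O (5 mol %), 5 Å MS, CH2Cl2, 0 °C to rt
Reagents that add atoms: none
Why: Acid-catalysed exchange at the peroxyhemiketal carbon (through the peroxycarbenium ion, as in the known conversion of 3-hydroxy- into 3-alkoxy-1,2-dioxolanes) lets the ester carbonyl of the cis arm capture C5 and expel methanol, so both C5 epimers converge on the one bridged lactone that the C3 centre allows.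

Step 4
Reactants: 6 (1S,5R)-1,5-dimethyl-2,6,7-trioxabicyclo[3.2.1]octan-3-one; 7 trimethyl(prop-2-en-1-yl)silane
Product: 9 2-[(3R,5S)-3,5-dimethyl-5-(prop-2-en-1-yl)-1,2-dioxolan-3-yl]acetic acid, via trimethylsilyl ester 8 (not isolated)
Conditions: 7 (3 equiv), TMSOTf (0.3 equiv), CH2Cl2, −78 to −40 °C; pH 4 aqueous work-up
Reagents that add atoms: none
Why: Hosomi–Sakurai allylation of a peroxycarbenium ion: TMSOTf silylates the lactone carbonyl, the C5–O(acyl) bond ionises to the O1-stabilised cation whose silyl carboxylate stays tethered through C3 on the face it has left, 7 adds through its terminal carbon to the opposite face, and loss of Me3Si+ (which carries the chain) gives silyl ester 8, hydrolysed on work-up. The closest known reactions are the Lewis-acid-mediated allylation of 3-alkoxy-1,2-dioxolanes and other peroxyketals with allylsilanes and the anti-selective C-allylation of bridged bicyclic ketals such as 1,6-anhydro sugars. No ring is closed: the six-membered lactone ring is opened and the 1,2-dioxolane is kept. The new stereocentre C5 is controlled by C3 through the bridge, because the departing carboxyl oxygen covers the face cis to the arm, so the allyl group should enter trans to the arm and the methyl group end cis to it (inversion at C5, giving 5S). The step needs ionisation of C5–O(acyl) and not of C5–O1 (carboxylate is the better leaving group, O1 the better donor), attack at C5 and not at the far less electrophilic silylated acyl carbon, and an intact O–O bond (substoichiometric silyl triflate, low temperature).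

Step 5
Reactants: 10 hex-5-en-1-ol
Product: 11 5-(hex-5-en-1-ylsulfanyl)-1-phenyl-1H-tetrazole
Conditions: 1-phenyl-1H-tetrazole-5-thiol, PPh3, DIAD, THF, 0 °C to rt
Reagents that add atoms: 1-phenyl-1H-tetrazole-5-thiol, Sc1nnnn1-c1ccccc1
Why: Mitsunobu thioetherification of a primary alcohol; the terminal alkene is inert.

Step 6
Reactants: 11 5-(hex-5-en-1-ylsulfanyl)-1-phenyl-1H-tetrazole
Product: 12 5-(hex-5-en-1-ylsulfonyl)-1-phenyl-1H-tetrazole
Conditions: (NH4)6Mo7O24·4H2O (10 mol %), 30% aq. H2O2 (5 equiv), EtOH, 0 °C to rt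
Reagents that add atoms: hydrogen peroxide, OO
Why: Molybdate-catalysed peroxide oxidation of sulfide to sulfone is much faster than epoxidation of a monosubstituted alkene.

Step 7
Reactants: 9 2-[(3R,5S)-3,5-dimethyl-5-(prop-2-en-1-yl)-1,2-dioxolan-3-yl]acetic acid; 12 5-(hex-5-en-1-ylsulfonyl)-1-phenyl-1H-tetrazole
Product: 13 2-[(3R,5S)-3,5-dimethyl-5-{7-[(1-phenyl-1H-tetrazol-5-yl)sulfonyl]hept-2-en-1-yl}-1,2-dioxolan-3-yl]acetic acid (E/Z mixture)
Conditions: 12 (3 equiv), Hoveyda–Grubbs second-generation catalyst (H2IMes)Cl2Ru=CH(2-iPrOC6H4) (5 mol %), CH2Cl2, 40 °C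
Reagents that add atoms: none
Why: Olefin cross-metathesis of two unhindered terminal alkenes with a phosphine-free ruthenium alkylidene, which tolerates dialkyl peroxides and free acids; excess 12 suppresses the homodimer of 9, and the alkene geometry is immaterial because the bond is saturated next.

Step 8
Reactants: 13 2-[(3R,5S)-3,5-dimethyl-5-{7-[(1-phenyl-1H-tetrazol-5-yl)sulfonyl]hept-2-en-1-yl}-1,2-dioxolan-3-yl]acetic acid
Product: 14 2-[(3R,5S)-3,5-dimethyl-5-{7-[(1-phenyl-1H-tetrazol-5-yl)sulfonyl]heptyl}-1,2-dioxolan-3-yl]acetic acid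
Conditions: 2-nitrobenzenesulfonohydrazide (6 equiv, in portions), Et3N, CH2Cl2, rt
Reagents that add atoms: none
Why: Diimide reduction transfers H2 to the isolated disubstituted alkene in a concerted syn addition without touching the O–O bond, the sulfone or the tetrazole, which catalytic hydrogenation would not allow.

Step 9
Reactants: 15 prop-2-yn-1-ol; 16 (2Z)-1-bromopent-2-ene
Product: 17 (5Z)-oct-5-en-2-yn-1-ol
Conditions: CuI (10 mol %), K2CO3 (1.5 equiv), n-Bu4NBr (10 mol %), DMF, rt
Reagents that add atoms: none
Why: Copper-catalysed coupling of a terminal alkyne with a primary allylic bromide joins at the CH2 terminus with the Z alkene kept, giving the skipped enyne.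

Step 10
Reactants: 17 (5Z)-oct-5-en-2-yn-1-ol
Product: 19 (2E,5Z)-octa-2,5-dien-1-ol, via cyclic alkenylalanate 18 (not isolated)
Conditions: LiAlH4 (1.5 equiv), THF, 0 °C to rt; aqueous work-up
Reagents that add atoms: none
Why: Alkoxide-directed trans-hydroalumination of the propargylic alcohol and protonolysis give the E allylic alcohol, while the isolated Z alkene is not reduced.

Step 11
Reactants: 19 (2E,5Z)-octa-2,5-dien-1-ol
Product: 20 (2E,5Z)-octa-2,5-dienal
Conditions: Dess–Martin periodinane (1.2 equiv), CH2Cl2, 0 °C; used at once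
Reagents that add atoms: none
Why: Dess–Martin oxidation of the allylic alcohol is non-basic, so the skipped Z alkene should not move into conjugation.

Step 12
Reactants: 14 2-[(3R,5S)-3,5-dimethyl-5-{7-[(1-phenyl-1H-tetrazol-5-yl)sulfonyl]heptyl}-1,2-dioxolan-3-yl]acetic acid; 20 (2E,5Z)-octa-2,5-dienal
Product: 21 2-[(3R,5S)-3,5-dimethyl-5-[(7E,9E,12Z)-pentadeca-7,9,12-trien-1-yl]-1,2-dioxolan-3-yl]acetic acid (CNP0215994.1)
Conditions: KHMDS (2.2 equiv), DME, −70 °C; then 20 (1.3 equiv), −70 °C to rt; dilute aq. HCl to pH 4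
Reagents that add atoms: none
Why: Julia–Kocienski olefination: the first equivalent of base forms the carboxylate (which also guards the β-peroxy acid against E1cB ring opening), the second metalates the sulfone, and addition to the enal, Smiles rearrangement and loss of SO2 and the tetrazolone should form C7'=C8' E-selectively, while C9'=C10' (E) and C12'=C13' (Z) come unchanged from 20.

Compound list
1 | 4,6-dimethyl-2H-pyran-2-one | O=C1C=C(C)C=C(C)O1 | starting material
2 | sodium (2Z,4Z)-6-methoxy-4-methyl-6-oxohexa-2,4-dien-2-olate | C/C([O-])=C/C(C)=C\C(=O)OC.[Na+] | intermediate (not isolated)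
3 | methyl (2Z)-3-methyl-5-oxohex-2-enoate | CC(=O)C/C(C)=C\C(=O)OC | intermediate
4 | methyl (3R)-3-hydroperoxy-3-methyl-5-oxohexanoate | CC(=O)C[C@@](C)(OO)CC(=O)OC | intermediate (not isolated)
5 | methyl 2-[(3R)-5-hydroxy-3,5-dimethyl-1,2-dioxolan-3-yl]acetate (both C5 epimers) | COC(=O)C[C@@]1(C)CC(C)(O)OO1 | intermediate
6 | (1S,5R)-1,5-dimethyl-2,6,7-trioxabicyclo[3.2.1]octan-3-one | C[C@@]12C[C@](C)(CC(=O)O2)OO1 | intermediate
7 | trimethyl(prop-2-en-1-yl)silane | C=CC[Si](C)(C)C | starting material
8 | trimethylsilyl 2-[(3R,5S)-3,5-dimethyl-5-(prop-2-en-1-yl)-1,2-dioxolan-3-yl]acetate | C=CC[C@@]1(C)C[C@](C)(CC(=O)O[Si](C)(C)C)OO1 | intermediate (not isolated)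
9 | 2-[(3R,5S)-3,5-dimethyl-5-(prop-2-en-1-yl)-1,2-dioxolan-3-yl]acetic acid | C=CC[C@@]1(C)C[C@](C)(CC(=O)O)OO1 | intermediate
10 | hex-5-en-1-ol | C=CCCCCO | starting material
11 | 5-(hex-5-en-1-ylsulfanyl)-1-phenyl-1H-tetrazole | C=CCCCCSc1nnnn1-c1ccccc1 | intermediate
12 | 5-(hex-5-en-1-ylsulfonyl)-1-phenyl-1H-tetrazole | C=CCCCCS(=O)(=O)c1nnnn1-c1ccccc1 | intermediate
13 | 2-[(3R,5S)-3,5-dimethyl-5-{7-[(1-phenyl-1H-tetrazol-5-yl)sulfonyl]hept-2-en-1-yl}-1,2-dioxolan-3-yl]acetic acid (E/Z mixture) | O=S(=O)(CCCCC=CC[C@@]1(C)C[C@](C)(CC(=O)O)OO1)c1nnnn1-c1ccccc1 | intermediate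
14 | 2-[(3R,5S)-3,5-dimethyl-5-{7-[(1-phenyl-1H-tetrazol-5-yl)sulfonyl]heptyl}-1,2-dioxolan-3-yl]acetic acid | O=S(=O)(CCCCCCC[C@@]1(C)C[C@](C)(CC(=O)O)OO1)c1nnnn1-c1ccccc1 | intermediate
15 | prop-2-yn-1-ol | C#CCO | starting material
16 | (2Z)-1-bromopent-2-ene | BrC/C=C\CC | starting material
17 | (5Z)-oct-5-en-2-yn-1-ol | OCC#CC/C=C\CC | intermediate
18 | lithium 2,2-dihydrido-3-[(2Z)-pent-2-en-1-yl]-2,5-dihydro-1,2-oxaluminol-2-uide | [Li+].CC/C=C\CC1=CCO[AlH2-]1 | intermediate (not isolated)
19 | (2E,5Z)-octa-2,5-dien-1-ol | OC/C=C/C/C=C\CC | intermediate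
20 | (2E,5Z)-octa-2,5-dienal | O=C/C=C/C/C=C\CC | intermediate
21 | 2-[(3R,5S)-3,5-dimethyl-5-[(7E,9E,12Z)-pentadeca-7,9,12-trien-1-yl]-1,2-dioxolan-3-yl]acetic acid | CC/C=C\C/C=C/C=C/CCCCCC[C@@]1(C)C[C@](C)(CC(=O)O)OO1 | target

Total step count: 12. Longest linear sequence: 7 (steps 1, 2, 3, 4, 7, 8, 12).

Steps most likely to fail

Step 2. The facial selectivity at C3 may be poor if both iminium geometries react; the peroxy-enamine may close to an epoxide instead of being protonated; the catalyst may be held as the stable push–pull dienamine; 3 may return to the pyranone. The fallback builds the ring racemically by known chemistry and resolves it. From 3, urea–hydrogen peroxide with Sc(OTf)3 in MeOH would give methyl (2Z)-5-hydroperoxy-5-methoxy-3-methylhex-2-enoate F1. Et2NH in CF3CH2OH would close it by intramolecular peroxy-Michael addition to methyl 2-(5-methoxy-3,5-dimethyl-1,2-dioxolan-3-yl)acetate F2 (racemic, both diastereomers). Wet TsOH in CH2Cl2 would convert it into racemic 1,5-dimethyl-2,6,7-trioxabicyclo[3.2.1]octan-3-one F3, and preparative chromatography on a chiral stationary phase would deliver 6.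

Step 4. Facial control may be lost if the cation escapes its tethered carboxylate; the allyl group may add at the acyl carbon; the Lewis acid may trigger O–O heterolysis. The fallback gives up the relay for a separation. From 5, MeOH and TsOH would give methyl 2-[(3R)-5-methoxy-3,5-dimethyl-1,2-dioxolan-3-yl]acetate F4. The established SnCl4-mediated allylation of alkoxydioxolanes with 7 would give methyl 2-[(3R,5S)-3,5-dimethyl-5-(prop-2-en-1-yl)-1,2-dioxolan-3-yl]acetate F5 and its C5 epimer methyl 2-[(3R,5R)-3,5-dimethyl-5-(prop-2-en-1-yl)-1,2-dioxolan-3-yl]acetate F6, separated by chromatography. LiOH in THF–H2O at 0 °C would hydrolyse F5 to 9.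

Step 12. E selectivity at the new double bond may be incomplete, and the base may move the skipped double bond of the dienal into conjugation before addition. The fallback puts the aldehyde on the peroxide and the carbanion on the side chain. From 9, cross-metathesis with 10 under the conditions of step 7 would give 2-[(3R,5S)-5-(7-hydroxyhept-2-en-1-yl)-3,5-dimethyl-1,2-dioxolan-3-yl]acetic acid F7. Diimide reduction as in step 8 would give 2-[(3R,5S)-5-(7-hydroxyheptyl)-3,5-dimethyl-1,2-dioxolan-3-yl]acetic acid F8, and Dess–Martin oxidation would give 2-[(3R,5S)-3,5-dimethyl-5-(7-oxoheptyl)-1,2-dioxolan-3-yl]acetic acid F9. From 19, CBr4 and PPh3 would give (2E,5Z)-1-bromoocta-2,5-diene F10, and sodium diethyl phosphite (Michaelis–Becker reaction) would give diethyl [(2E,5Z)-octa-2,5-dien-1-yl]phosphonate F11. Horner–Wadsworth–Emmons olefination of F9 with F11 (LiHMDS, 2.1 equiv, THF, −78 to 0 °C) would come back to the route at 21.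

Further compounds
F1 | step 2 | methyl (2Z)-5-hydroperoxy-5-methoxy-3-methylhex-2-enoate (racemic) | CC(OC)(OO)C/C(C)=C\C(=O)OC
F2 | step 2 | methyl 2-(5-methoxy-3,5-dimethyl-1,2-dioxolan-3-yl)acetate (racemic, both diastereomers) | COC(=O)CC1(C)CC(C)(OC)OO1
F3 | step 2 | 1,5-dimethyl-2,6,7-trioxabicyclo[3.2.1]octan-3-one (racemic) | CC12CC(C)(CC(=O)O2)OO1
F4 | step 4 | methyl 2-[(3R)-5-methoxy-3,5-dimethyl-1,2-dioxolan-3-yl]acetate (both C5 epimers) | COC(=O)C[C@@]1(C)CC(C)(OC)OO1
F5 | step 4 | methyl 2-[(3R,5S)-3,5-dimethyl-5-(prop-2-en-1-yl)-1,2-dioxolan-3-yl]acetate | C=CC[C@@]1(C)C[C@](C)(CC(=O)OC)OO1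
F6 | step 4 | methyl 2-[(3R,5R)-3,5-dimethyl-5-(prop-2-en-1-yl)-1,2-dioxolan-3-yl]acetate | C=CC[C@]1(C)C[C@](C)(CC(=O)OC)OO1
F7 | step 12 | 2-[(3R,5S)-5-(7-hydroxyhept-2-en-1-yl)-3,5-dimethyl-1,2-dioxolan-3-yl]acetic acid (E/Z mixture) | OCCCCC=CC[C@@]1(C)C[C@](C)(CC(=O)O)OO1
F8 | step 12 | 2-[(3R,5S)-5-(7-hydroxyheptyl)-3,5-dimethyl-1,2-dioxolan-3-yl]acetic acid | OCCCCCCC[C@@]1(C)C[C@](C)(CC(=O)O)OO1
F9 | step 12 | 2-[(3R,5S)-3,5-dimethyl-5-(7-oxoheptyl)-1,2-dioxolan-3-yl]acetic acid | O=CCCCCCC[C@@]1(C)C[C@](C)(CC(=O)O)OO1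
F10 | step 12 | (2E,5Z)-1-bromoocta-2,5-diene | BrC/C=C/C/C=C\CC
F11 | step 12 | diethyl [(2E,5Z)-octa-2,5-dien-1-yl]phosphonate | CCOP(=O)(OCC)C/C=C/C/C=C\CC
A1 | direct plan | (2S,3S,5S,6S)-2,3:5,6-diepoxy-3,5-dimethylheptane-1,7-diol | C[C@]1(O[C@H]1CO)C[C@]2(C)O[C@H]2CO
A2 | direct plan | (1S,1'S)-1,1'-[(3R,5R)-3,5-dimethyl-1,2-dioxolane-3,5-diyl]di(ethane-1,2-diol) | OC[C@H](O)[C@@]1(C)C[C@](C)([C@@H](O)CO)OO1
A3 | direct plan | 2,2'-[(3S,5S)-3,5-dimethyl-1,2-dioxolane-3,5-diyl]di(ethan-1-ol) | OCC[C@@]1(C)C[C@](C)(CCO)OO1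
A4 | direct plan | 2-[(3S,5R)-5-(2-bromoethyl)-3,5-dimethyl-1,2-dioxolan-3-yl]ethan-1-ol | BrCC[C@@]1(C)C[C@](C)(CCO)OO1
A5 | direct plan | 9-[(5E,7E,10Z)-trideca-5,7,10-trien-1-yl]-9-borabicyclo[3.3.1]nonane | CC/C=C\C/C=C/C=C/CCCCB1C2CCCC1CCC2
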